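## The problem

Target 12 is a 7-methoxycoumarin whose C6 carries a branched four-carbon chain, C1'(O-isovaleryl)–C2'(OH)–C3'(CH3)2OH. No ring has to be built beyond the pyranone, so the task is to attach and oxygenate an open chain at one defined ring position. C6 lies ortho to the methoxy group, and electrophilic substitution of 7-methoxycoumarin does not choose reliably between C6, C8 and C3, so the C6 handle is best carried in with the benzene starting material. There are two stereocentres, C1' (S) and C2' (R), adjacent and syn (threo); C3' is not stereogenic. Either centre could direct the other, but the arene is achiral, so the absolute sense must come from a reagent or catalyst, ideally for both centres at once. Three oxygens sit on neighbouring carbons and only the benzylic one is acylated; an ester on O1' beside a free O2' hydroxyl can migrate under base, so the acyl group must be placed while O2' is masked, and O2' must be released without base. The lactone and its C3=C4 bond do not tolerate hydroxide, alkoxide, hydride, hard nucleophiles at ambient temperature or long irradiation, and the benzylic ester on an electron-rich ring and the tertiary carbinol do not tolerate strong acid. The enabling feature is that C1' and C2' are neighbouring carbinol carbons while C3' bears an oxygen and two methyl groups: read C3' as the carbonyl of a methyl ketone, and C1'–C2' becomes the bond of an aldol between an aryl aldehyde at C6 and the oxygenated carbon of a protected hydroxyacetone.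

## Retrosynthesis

**12 to 11.** The last operation should change only a protecting group, so 12 is traced to its C2' silyl ether 11 by cutting the O2'–Si bond. A cyclic acetal over O2'/O3' would need stronger acid to remove, and an acetal over O1'/O2' would erase the difference between the two secondary oxygens. Compound 11 is no simpler in skeleton, but it stores the regiochemical information. The forward step must free O2' under acidic fluoride, so that the neighbouring ester never meets a base while the hydroxyl is free.

**11 to 9 and 10.** The ester C–O bond at O1' is cut, giving diol 9 and isovaleric anhydride 10. In 9 only O1' (secondary, benzylic) and O3' (tertiary) are free and O2' is silylated, so acylation has a single reasonable site. Acylating a triol instead would require a choice between two secondary hydroxyls. The forward step must acylate a hindered secondary hydroxyl without moving the silyl group.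

**9 to 8.** One C3'–CH3 bond is cut, turning the tertiary carbinol into the methyl ketone 8. No stereocentre is touched, because C3' receives a second, identical methyl group. This cut is what converts C1'–C2' into an aldol bond. The forward step needs a methyl nucleophile that takes the ketone in preference to the lactone and does not provoke retro-aldol cleavage.

**8 to 6 and 7.** The C1'–C2' bond is cut, giving aldehyde 6 and silyloxy ketone 7. The neighbouring cuts are worse: C6–C1' would need a chain with both stereocentres already made, and C2'–C3' would need a configurationally fragile α-hydroxy aldehyde. The chosen cut gives two achiral pieces of similar size, sets both stereocentres in one step, and delivers O1' free and O2' protected, which is the differentiation the end game needs. The forward reaction must be regioselective for the oxygenated carbon of 7, syn-selective and enantioselective; an L-configured primary amino acid catalyst (specified in step 4) is chosen for this.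

**6 to 4.** The formyl carbon is traced to a vinyl group, the C=C bond of 4 being cleaved through diol 5. Direct formylation of the coumarin would not be regioselective, and a formyl group present earlier would compete in the olefination that builds the pyranone. The forward step must oxidise the styrene-type alkene and leave the electron-poor C3=C4 bond alone.

**4 to 3.** The C6–vinyl bond is cut, giving aryl bromide 3. A bromide is the simplest handle that survives pyranone formation and enters cross-coupling. The forward step needs a base that does not open the lactone.

**3 to 1.** The pyranone is opened at the C3=C4 double bond and the O1–C2 lactone bond, giving salicylaldehyde 1, a commercial compound that already has bromine and methoxy in the right places. The forward step is an olefination followed in the same flask by lactonisation of cinnamate 2.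

## Roads not taken

**Alternative 1:** The C2'–O and C3'–O bonds are traced to an oxirane, and the oxirane to the C2'=C3' double bond of the (R)-allylic alcohol A1, itself made from aldehyde 6. In the forward key step, mCPBA hydrogen-bonded to the C1' hydroxyl epoxidises the trisubstituted alkene. The methyl group cis to C1' forces the C1'–H bond into the alkene plane (A1,3 strain), so one face is offered and the threo epoxy alcohol A2 should result. Acylation of O1' and acid-catalysed hydration at the tertiary C3' would finish the synthesis. The merits are real: no silyl group is needed, no hard nucleophile comes near the lactone, and the threo preference is well founded for alkenes with a cis substituent. The weak points lie elsewhere.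
- The absolute configuration at C1' must be obtained in a separate enantioselective operation, so two stereo-defining steps replace one.
- A1 is benzylic and allylic on an electron-rich ring, and can ionise or transpose under the acid by-product of the peracid.
- In the final hydration the ester carbonyl can capture the developing cation at C3' through a six-membered acyloxonium ion, moving the acyl group to O3'.

In length this road is comparable or one step longer. It is better in avoiding protecting groups; the chosen plan sets against this a single catalytic step that makes both centres from achiral partners, and a silyl ether that also enforces the acylation site.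

**Alternative 2:** The C6–C1' bond is cut, giving bromide 3 and the tartrate-derived dioxolane acid A3. Under blue light with Ir[dF(CF3)ppy]2(dtbbpy)PF6, NiCl2·glyme, 4,4'-di-tert-butyl-2,2'-bipyridine and Cs2CO3, A3 would lose CO2 and the dioxolanyl radical would be coupled to 3, giving the trans-dioxolane A4. The merits are a chiral-pool source for C2', a C1' configuration set by the trans preference of the ring, and direct use of bromide 3, which saves the vinylation and cleavage steps. The weak points are several.
- Making A3 requires desymmetrising a tartrate diester, with two methyl groups added to one ester only.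
- The C1' configuration depends on how the dioxolanyl radical is captured at nickel, which is expected to be trans but is substrate-dependent.
- The ortho-methoxy aryl bromide is a slow partner for nickel.
- The coumarin can dimerise by [2+2] cycloaddition if the iridium sensitiser transfers triplet energy to it.
- The acetonide of A4 ties together exactly O1' and O2', so after its removal both secondary hydroxyls are free and the acylation has nothing to tell them apart.

This road reaches the carbon skeleton about two steps sooner. The chosen plan sets against that a key step of a precedented type for aromatic aldehydes and a product in which O1' and O2' are already differentiated.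

**Alternative 3:** Both carbinol C–H bonds are cut, giving the 1,2-dione A5, which could come from bromide 3 by alkynylation and oxidation of the triple bond. One enantiomer of RuCl(p-cymene)(TsDPEN) with HCO2H/Et3N would reduce the aryl ketone under catalyst control. The remaining α-hydroxy ketone is configurationally labile, so the second reduction would select dynamically and give the syn triol A6. This is the shortest road to the full oxygenation pattern, it makes both stereocentres in one catalytic step, and it uses no organometallic reagent near the lactone; in step count it is better than the chosen plan. Its weak points are two.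
- The precedent rests on diaryl diketones. Here the second carbonyl is aliphatic and flanked by a tertiary carbinol, so catalyst recognition at C2' is uncertain and the enediol equilibration could also move the carbonyl between C1' and C2'.
- A6 has O1' and O2' both free, so the isovalerate would have to choose the benzylic hydroxyl over its neighbour, under basic conditions in which the ester can migrate.

The chosen plan is longer but answers exactly this point: its aldol product is formed with O2' silylated and O1' free.

Key step: step 4

Assumption: ketone 7 is taken as a purchased silyl ether; prepared in-house from the parent hydroxy ketone it would add one routine silylation, which is not counted.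

## Route

Step 1
Reactants: 1 5-bromo-2-hydroxy-4-methoxybenzaldehyde
Product: 3 6-bromo-7-methoxy-2H-chromen-2-one, via ethyl hydroxycinnamate 2 (not isolated)
Conditions: Ph3P=CHCO2Et (1.3 equiv), PhNEt2, reflux (ca. 215 °C)
Reagents that add atoms: ethyl (triphenylphosphoranylidene)acetate, CCOC(=O)C=P(c1ccccc1)(c1ccccc1)c1ccccc1
Why: Wittig olefination of the salicylaldehyde with the stabilised ylide should give cinnamate 2, whose E and Z forms interconvert at this temperature; the Z ester closes by intramolecular transesterification with loss of ethanol (domino Wittig–lactonisation), and bromine and methoxy end up at C6 and C7 by construction.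

Step 2
Reactants: 3 6-bromo-7-methoxy-2H-chromen-2-one
Product: 4 6-ethenyl-7-methoxy-2H-chromen-2-one
Conditions: CH2=CHBF3K (1.3 equiv), PdCl2(dppf)·CH2Cl2 (3 mol %), Et3N (3 equiv), n-PrOH, reflux
Reagents that add atoms: potassium vinyltrifluoroborate, [K+].C=C[B-](F)(F)F
Why: Suzuki–Miyaura vinylation: zerovalent palladium inserts into the C6–Br bond, the vinyl group is transferred from boron and reductive elimination forms the C6–vinyl bond; the amine base in propanol is chosen so that no hydroxide or carbonate opens the lactone.

Step 3
Reactants: 4 6-ethenyl-7-methoxy-2H-chromen-2-one
Product: 6 7-methoxy-2-oxo-2H-chromene-6-carbaldehyde, via vicinal diol 5 (not isolated)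
Conditions: OsO4 (2 mol %), NaIO4 (4 equiv), 2,6-lutidine (2 equiv), dioxane/H2O (3:1), rt
Reagents that add atoms: osmium tetroxide, O=[Os](=O)(=O)=O; sodium periodate (terminal oxidant that restores it), [Na+].[O-]I(=O)(=O)=O
Why: Lemieux–Johnson oxidation: OsO4 should dihydroxylate the terminal, arene-conjugated alkene much faster than the electron-poor C3=C4 bond of the pyranone, and periodate cleaves diol 5 to the aldehyde and reoxidises the reduced osmium; 2,6-lutidine speeds the cleavage and suppresses over-oxidation.

Step 4
Reactants: 6 7-methoxy-2-oxo-2H-chromene-6-carbaldehyde; 7 1-(tert-butyldimethylsilyloxy)propan-2-one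
Product: 8 6-[(1S,2R)-2-(tert-butyldimethylsilyloxy)-1-hydroxy-3-oxobutyl]-7-methoxy-2H-chromen-2-one
Conditions: O-tBu-L-Thr (20 mol %), 7 (5 equiv), NMP/H2O (97:3), 4 °C → rt
Reagents that add atoms: none
Why: The primary amine of O-tert-butyl-L-threonine condenses with ketone 7 and the iminium ion tautomerises to the enamine on the oxygenated carbon, where an N–H···O hydrogen bond to the silyl ether oxygen holds the Z geometry; this enamine adds to the aldehyde carbon of 6, whose carbonyl oxygen is hydrogen-bonded to the catalyst's carboxylic acid in a closed chair-like transition state, and hydrolysis of the product iminium ion releases 8 and the catalyst. The closest known reaction type is the primary-amino-acid-catalysed syn-selective direct aldol of O-protected hydroxyacetone with aromatic aldehydes. The step forms only the C1'–C2' bond and closes no ring. C2' (R) is fixed by the Z-enamine geometry together with the enamine face that the acid-bound aldehyde can reach, and C1' (S) by the aldehyde face exposed when the aryl group sits equatorial in that chair; both follow from the L configuration of the catalyst, whose antipode would give the mirror image. The step needs branched over linear regiochemistry, syn over anti and one enantiomer: the first two come from the hydrogen-bonded Z-enamine, which a secondary amine cannot form, and the third from the catalyst. On the substrate side, 6 has no α-hydrogen and cannot self-condense, its only strong donor is the ortho methoxy group while the para lactone oxygen and the meta enoate keep the carbonyl electrophilic, and the lactone is inert to the neutral amino acid. The excess of 7 should drive conversion, and stopping before full equilibration should protect the syn ratio against retro-aldol erosion.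

Step 5
Reactants: 8 6-[(1S,2R)-2-(tert-butyldimethylsilyloxy)-1-hydroxy-3-oxobutyl]-7-methoxy-2H-chromen-2-one
Product: 9 6-[(1S,2R)-2-(tert-butyldimethylsilyloxy)-1,3-dihydroxy-3-methylbutyl]-7-methoxy-2H-chromen-2-one
Conditions: MeMgBr (3.5 equiv), CeCl3 (3.5 equiv), THF, −78 °C; aq. NH4Cl at −78 °C
Reagents that add atoms: methylmagnesium bromide, C[Mg]Br
Why: Organocerium 1,2-addition: the weakly basic methylcerium reagent should add to the ketone after the C1' hydroxyl is deprotonated, without enolising C2' and without touching the far less electrophilic lactone at −78 °C; C3' receives a second methyl group and is not stereogenic, and the cold quench is meant to forestall silyl migration between the alkoxides.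

Step 6
Reactants: 9 6-[(1S,2R)-2-(tert-butyldimethylsilyloxy)-1,3-dihydroxy-3-methylbutyl]-7-methoxy-2H-chromen-2-one; 10 3-methylbutanoic anhydride
Product: 11 (1S,2R)-2-(tert-butyldimethylsilyloxy)-3-hydroxy-1-(7-methoxy-2-oxo-2H-chromen-6-yl)-3-methylbutyl 3-methylbutanoate
Conditions: 10 (1.5 equiv), DMAP (0.2 equiv), Et3N (2 equiv), CH2Cl2, 0 °C → rt
Reagents that add atoms: none
Why: DMAP-catalysed acylation through the acylpyridinium ion: O2' is silylated and the tertiary O3' hydroxyl is too hindered to compete under these conditions, so the ester should form only at the secondary benzylic O1', with C1' and C2' untouched.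

Step 7
Reactants: 11 (1S,2R)-2-(tert-butyldimethylsilyloxy)-3-hydroxy-1-(7-methoxy-2-oxo-2H-chromen-6-yl)-3-methylbutyl 3-methylbutanoate
Product: 12 (1S,2R)-2,3-dihydroxy-1-(7-methoxy-2-oxo-2H-chromen-6-yl)-3-methylbutyl 3-methylbutanoate
Conditions: HF·pyridine, pyridine, THF, 0 °C → rt
Reagents that add atoms: none
Why: Fluoride-mediated cleavage of the silyl ether under buffered, mildly acidic conditions: the Si–O bond is cut while neither the lactone nor the ester meets a basic alkoxide, so the isovalerate should stay on O1' and both stereocentres are unchanged.

## Compound list

1 | 5-bromo-2-hydroxy-4-methoxybenzaldehyde | COc1cc(O)c(C=O)cc1Br | starting material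
2 | ethyl 3-(5-bromo-2-hydroxy-4-methoxyphenyl)prop-2-enoate (E and Z forms interconverting at the reaction temperature) | CCOC(=O)C=Cc1cc(Br)c(OC)cc1O | intermediate (not isolated)
3 | 6-bromo-7-methoxy-2H-chromen-2-one | COc1cc2oc(=O)ccc2cc1Br | intermediate
4 | 6-ethenyl-7-methoxy-2H-chromen-2-one | COc1cc2oc(=O)ccc2cc1C=C | intermediate
5 | 6-(1,2-dihydroxyethyl)-7-methoxy-2H-chromen-2-one (racemic) | COc1cc2oc(=O)ccc2cc1C(O)CO | intermediate (not isolated)
6 | 7-methoxy-2-oxo-2H-chromene-6-carbaldehyde | COc1cc2oc(=O)ccc2cc1C=O | intermediate
7 | 1-(tert-butyldimethylsilyloxy)propan-2-one | CC(=O)CO[Si](C)(C)C(C)(C)C | starting material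
8 | 6-[(1S,2R)-2-(tert-butyldimethylsilyloxy)-1-hydroxy-3-oxobutyl]-7-methoxy-2H-chromen-2-one | COc1cc2oc(=O)ccc2cc1[C@H](O)[C@@H](O[Si](C)(C)C(C)(C)C)C(C)=O | intermediate
9 | 6-[(1S,2R)-2-(tert-butyldimethylsilyloxy)-1,3-dihydroxy-3-methylbutyl]-7-methoxy-2H-chromen-2-one | COc1cc2oc(=O)ccc2cc1[C@H](O)[C@@H](O[Si](C)(C)C(C)(C)C)C(C)(C)O | intermediate
10 | 3-methylbutanoic anhydride (isovaleric anhydride) | CC(C)CC(=O)OC(=O)CC(C)C | starting material
11 | (1S,2R)-2-(tert-butyldimethylsilyloxy)-3-hydroxy-1-(7-methoxy-2-oxo-2H-chromen-6-yl)-3-methylbutyl 3-methylbutanoate | COc1cc2oc(=O)ccc2cc1[C@H](OC(=O)CC(C)C)[C@@H](O[Si](C)(C)C(C)(C)C)C(C)(C)O | intermediate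
12 | (1S,2R)-2,3-dihydroxy-1-(7-methoxy-2-oxo-2H-chromen-6-yl)-3-methylbutyl 3-methylbutanoate | COc1cc2oc(=O)ccc2cc1[C@H](OC(=O)CC(C)C)[C@@H](O)C(C)(C)O | target

## Step count and least certain steps

Total: 7 steps. Longest linear sequence: 7 steps (1 to 12); ketone 7 and anhydride 10 enter as purchased materials.

**Step 4 (key step).** The most likely failure is slow addition of the enamine to an ortho-substituted, moderately electron-rich aldehyde. Long reaction times would then allow retro-aldol equilibration to erode the syn ratio and allow dehydration of the aldol towards the aryl-conjugated enone. Reaction at the methyl side of the ketone is a lesser risk. The fallback sets out from 6 and returns at 8, making the same C1'–C2' bond under stoichiometric control. (R)-4-Benzyloxazolidin-2-one is N-acylated with (tert-butyldimethylsilyloxy)acetyl chloride to give (R)-4-benzyl-3-[(tert-butyldimethylsilyloxy)acetyl]oxazolidin-2-one F1. Its Z boron enolate (Bu2BOTf, Et3N, CH2Cl2, −78 °C) should add to 6 in an Evans syn aldol, giving (R)-4-benzyl-3-[(2R,3S)-2-(tert-butyldimethylsilyloxy)-3-hydroxy-3-(7-methoxy-2-oxo-2H-chromen-6-yl)propanoyl]oxazolidin-2-one F2. Transamidation with Me(MeO)NH·HCl/AlMe3 at −20 to 0 °C, helped by the free β-hydroxyl and kept cold to spare the lactone, gives (2R,3S)-2-(tert-butyldimethylsilyloxy)-3-hydroxy-N-methoxy-3-(7-methoxy-2-oxo-2H-chromen-6-yl)-N-methylpropanamide F3. MeMgBr in THF at −78 to 0 °C then converts F3 into 8.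

**Step 5.** The most likely failure is retro-aldol cleavage of the C1'–C2' bond through the metal alkoxide of the free benzylic hydroxyl. Enolisation at C2' and attack on the lactone carbonyl become possible if the mixture warms. The fallback sets out from 8 and returns at 9, removing the free hydroxyl for the duration of the addition. TESOTf and 2,6-lutidine in CH2Cl2 at −78 °C give 6-[(1S,2R)-2-(tert-butyldimethylsilyloxy)-3-oxo-1-(triethylsilyloxy)butyl]-7-methoxy-2H-chromen-2-one F4. MeMgBr/CeCl3 in THF at −78 °C gives 6-[(1S,2R)-2-(tert-butyldimethylsilyloxy)-3-hydroxy-3-methyl-1-(triethylsilyloxy)butyl]-7-methoxy-2H-chromen-2-one F5. PPTS in MeOH at 0 °C then removes the triethylsilyl ether selectively in the presence of the tert-butyldimethylsilyl ether and delivers 9.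

**Step 7.** The most likely failure is migration of the isovaleryl group from O1' to the newly freed O2', favoured if cleavage of the hindered silyl ether is slow and has to be forced. Ionisation of the benzylic ester under too much acid is a second risk. The fallback sets out from 6 and returns at 12, carrying a more labile silyl group through the same sequence so that the last unmasking needs only weak aqueous acid for a short time. Hydroxyacetone is silylated with TESCl and imidazole to give 1-(triethylsilyloxy)propan-2-one F6. The step 4 aldol with 6 gives 6-[(1S,2R)-1-hydroxy-3-oxo-2-(triethylsilyloxy)butyl]-7-methoxy-2H-chromen-2-one F7. MeMgBr/CeCl3 gives 6-[(1S,2R)-1,3-dihydroxy-3-methyl-2-(triethylsilyloxy)butyl]-7-methoxy-2H-chromen-2-one F8. Acylation with 10 and DMAP gives (1S,2R)-3-hydroxy-1-(7-methoxy-2-oxo-2H-chromen-6-yl)-3-methyl-2-(triethylsilyloxy)butyl 3-methylbutanoate F9. AcOH/THF/H2O at rt then gives 12.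

**Step 3.** The most likely failure is competing osmylation of the pyranone C3=C4 bond or over-oxidation of the electron-rich aldehyde if cleavage of the diol lags behind dihydroxylation. The fallback sets out from 3 and returns at 6, bypassing 4 and 5. It is a palladium-catalysed reductive carbonylation of the aryl bromide with CO/H2, Pd(OAc)2, di(1-adamantyl)-n-butylphosphine and TMEDA in toluene at 100 °C, which introduces the formyl group directly and makes no new intermediate.

## Further compounds

F1 | step 4 | (R)-4-benzyl-3-[(tert-butyldimethylsilyloxy)acetyl]oxazolidin-2-one | O=C1OC[C@@H](Cc2ccccc2)N1C(=O)CO[Si](C)(C)C(C)(C)C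
F2 | step 4 | (R)-4-benzyl-3-[(2R,3S)-2-(tert-butyldimethylsilyloxy)-3-hydroxy-3-(7-methoxy-2-oxo-2H-chromen-6-yl)propanoyl]oxazolidin-2-one | COc1cc2oc(=O)ccc2cc1[C@H](O)[C@@H](O[Si](C)(C)C(C)(C)C)C(=O)N1C(=O)OC[C@H]1Cc1ccccc1
F3 | step 4 | (2R,3S)-2-(tert-butyldimethylsilyloxy)-3-hydroxy-N-methoxy-3-(7-methoxy-2-oxo-2H-chromen-6-yl)-N-methylpropanamide | COc1cc2oc(=O)ccc2cc1[C@H](O)[C@@H](O[Si](C)(C)C(C)(C)C)C(=O)N(C)OC
F4 | step 5 | 6-[(1S,2R)-2-(tert-butyldimethylsilyloxy)-3-oxo-1-(triethylsilyloxy)butyl]-7-methoxy-2H-chromen-2-one | COc1cc2oc(=O)ccc2cc1[C@H](O[Si](CC)(CC)CC)[C@@H](O[Si](C)(C)C(C)(C)C)C(C)=O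
F5 | step 5 | 6-[(1S,2R)-2-(tert-butyldimethylsilyloxy)-3-hydroxy-3-methyl-1-(triethylsilyloxy)butyl]-7-methoxy-2H-chromen-2-one | COc1cc2oc(=O)ccc2cc1[C@H](O[Si](CC)(CC)CC)[C@@H](O[Si](C)(C)C(C)(C)C)C(C)(C)O
F6 | step 7 | 1-(triethylsilyloxy)propan-2-one | CC(=O)CO[Si](CC)(CC)CC
F7 | step 7 | 6-[(1S,2R)-1-hydroxy-3-oxo-2-(triethylsilyloxy)butyl]-7-methoxy-2H-chromen-2-one | COc1cc2oc(=O)ccc2cc1[C@H](O)[C@@H](O[Si](CC)(CC)CC)C(C)=O
F8 | step 7 | 6-[(1S,2R)-1,3-dihydroxy-3-methyl-2-(triethylsilyloxy)butyl]-7-methoxy-2H-chromen-2-one | COc1cc2oc(=O)ccc2cc1[C@H](O)[C@@H](O[Si](CC)(CC)CC)C(C)(C)O
F9 | step 7 | (1S,2R)-3-hydroxy-1-(7-methoxy-2-oxo-2H-chromen-6-yl)-3-methyl-2-(triethylsilyloxy)butyl 3-methylbutanoate | COc1cc2oc(=O)ccc2cc1[C@H](OC(=O)CC(C)C)[C@@H](O[Si](CC)(CC)CC)C(C)(C)O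
F0 | step 3 | none | none
A1 | alternative 1 | 6-[(1R)-1-hydroxy-3-methylbut-2-en-1-yl]-7-methoxy-2H-chromen-2-one | COc1cc2oc(=O)ccc2cc1[C@H](O)C=C(C)C
A2 | alternative 1 | 6-{(S)-[(2R)-3,3-dimethyloxiran-2-yl](hydroxy)methyl}-7-methoxy-2H-chromen-2-one | COc1cc2oc(=O)ccc2cc1[C@H](O)[C@H]1OC1(C)C
A3 | alternative 2 | (4R,5R)-5-(2-hydroxypropan-2-yl)-2,2-dimethyl-1,3-dioxolane-4-carboxylic acid | OC(=O)[C@@H]1OC(C)(C)O[C@H]1C(C)(C)O
A4 | alternative 2 | 6-[(4S,5R)-5-(2-hydroxypropan-2-yl)-2,2-dimethyl-1,3-dioxolan-4-yl]-7-methoxy-2H-chromen-2-one | COc1cc2oc(=O)ccc2cc1[C@@H]1OC(C)(C)O[C@H]1C(C)(C)O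
A5 | alternative 3 | 3-hydroxy-1-(7-methoxy-2-oxo-2H-chromen-6-yl)-3-methylbutane-1,2-dione | COc1cc2oc(=O)ccc2cc1C(=O)C(=O)C(C)(C)O
A6 | alternative 3 | 7-methoxy-6-[(1S,2R)-1,2,3-trihydroxy-3-methylbutyl]-2H-chromen-2-one | COc1cc2oc(=O)ccc2cc1[C@H](O)[C@@H](O)C(C)(C)O
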